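**Retrosynthetic overview**
1. Target 17 ⇐ global O-debenzylation of penta-benzyl ether 16.
2. 16 ⇐ hydroboration–oxidation of 4-aryl-2H-chromene 14; C2 controls C3 and C4 (all-trans upper unit).
3. Key step: 14 ⇐ acyclic bis-ether 13; both pyran rings close in one operation by C–C bond formation (F ring: epoxide–arene cyclialkylation, C4′–C4a′; C ring: alkyne hydroarylation, C4–C4a).
4. 13 ⇐ Sonogashira coupling of aryl bromide 7 with alkyne 12; the interflavan C4–C6′ bond is made as an aryl–alkyne bond.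
5. 7 and 12 ⇐ Mitsunobu etherifications (inversion) of erythro epoxy alcohol 4 and propargylic alcohol 11 with resorcinol monobenzyl ethers; all aromatic rings are bought.

Assumption: the SMILES is read as guibourtinidol-(4α→6)-ent-epifisetinidol, (2R,3S,4R)/(2′S,3′S); in step 5 the ProPhenol antipode used is whichever gives the (S)-silyl carbinol 10 (sense to be confirmed on the first batch).

**Route**

Step 1
Reactants: 1 3,4-bis(benzyloxy)benzaldehyde; 2 vinylmagnesium bromide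
Product: 3 rac-1-[3,4-bis(benzyloxy)phenyl]prop-2-en-1-ol
Conditions: THF, −78 → 0 °C; aq NH4Cl
Reagents that add atoms: none
Why: Grignard 1,2-addition to the aldehyde gives the racemic secondary allylic alcohol needed for kinetic resolution.

Step 2
Reactants: 3 rac-1-[3,4-bis(benzyloxy)phenyl]prop-2-en-1-ol
Product: 4 (R)-[3,4-bis(benzyloxy)phenyl][(2S)-oxiran-2-yl]methanol
Conditions: Ti(OiPr)4 (15 mol %), D-(−)-DIPT (20 mol %), t-BuOOH (0.45 equiv), 4 Å MS, CH2Cl2, −20 °C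
Reagents that add atoms: tert-butyl hydroperoxide, CC(C)(C)OO
Why: Sharpless kinetic resolution epoxidises the (S)-alcohol fast and erythro (anti) to the carbinol, which fixes both stereocentres of 4 (carbinol becomes R only by CIP priority change, oxirane S), while unreacted (R)-3 is separated.

Step 3
Reactants: 5 3-(benzyloxy)phenol
Product: 6 3-(benzyloxy)-4-bromophenol
Conditions: NBS (1.0 equiv), MeCN, −20 → 0 °C
Reagents that add atoms: N-bromosuccinimide, O=C1CCC(=O)N1Br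
Why: electrophilic aromatic bromination goes mainly para to the free OH (the stronger director); the minor ortho isomer is removed by chromatography.

Step 4
Reactants: 4 (R)-[3,4-bis(benzyloxy)phenyl][(2S)-oxiran-2-yl]methanol; 6 3-(benzyloxy)-4-bromophenol
Product: 7 2-(benzyloxy)-4-{(S)-[3,4-bis(benzyloxy)phenyl][(2S)-oxiran-2-yl]methoxy}-1-bromobenzene
Conditions: PPh3, DIAD, toluene, 0 °C → rt
Reagents that add atoms: none
Why: Mitsunobu etherification with SN2 inversion at the benzylic carbinol (the adjacent epoxide disfavours ionisation) turns the erythro alcohol into the threo aryl ether, setting future C2′ (S) next to C3′ (S), i.e. the 2,3-cis lower unit.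

Step 5
Reactants: 8 4-(benzyloxy)benzaldehyde; 9 ethynyltrimethylsilane
Product: 11 (R)-1-[4-(benzyloxy)phenyl]prop-2-yn-1-ol, via silyl carbinol 10 (not isolated)
Conditions: Me2Zn (3 equiv), ProPhenol (10 mol %), toluene, 0 °C; then K2CO3, MeOH, rt
Reagents that add atoms: none
Why: Zn–ProPhenol catalysed enantioselective alkynylation of the aldehyde sets the carbinol centre, and methanolysis of the C–Si bond frees the terminal alkyne.

Step 6
Reactants: 11 (R)-1-[4-(benzyloxy)phenyl]prop-2-yn-1-ol; 5 3-(benzyloxy)phenol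
Product: 12 1-(benzyloxy)-3-{[(1S)-1-[4-(benzyloxy)phenyl]prop-2-yn-1-yl]oxy}benzene
Conditions: PPh3, DIAD, toluene, −20 → 0 °C
Reagents that add atoms: none
Why: Mitsunobu etherification with inversion converts the (R)-alcohol into the (S)-aryl propargyl ether, which is the spatial arrangement of C2 (R) in the upper unit.

Step 7
Reactants: 7 2-(benzyloxy)-4-{(S)-[3,4-bis(benzyloxy)phenyl][(2S)-oxiran-2-yl]methoxy}-1-bromobenzene; 12 1-(benzyloxy)-3-{[(1S)-1-[4-(benzyloxy)phenyl]prop-2-yn-1-yl]oxy}benzene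
Product: 13 2-(benzyloxy)-1-{(3R)-3-[3-(benzyloxy)phenoxy]-3-[4-(benzyloxy)phenyl]prop-1-yn-1-yl}-4-{(S)-[3,4-bis(benzyloxy)phenyl][(2S)-oxiran-2-yl]methoxy}benzene
Conditions: PdCl2(MeCN)2 (3 mol %), XPhos (9 mol %), Cs2CO3, MeCN, 70 °C
Reagents that add atoms: none
Why: copper-free Sonogashira coupling of the electron-rich aryl bromide with the terminal alkyne makes the future C4–C6′ bond as an sp–sp2 bond without touching any stereocentre (the descriptor changes to R only by CIP priority).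

Step 8
Reactants: 13 2-(benzyloxy)-1-{(3R)-3-[3-(benzyloxy)phenoxy]-3-[4-(benzyloxy)phenyl]prop-1-yn-1-yl}-4-{(S)-[3,4-bis(benzyloxy)phenyl][(2S)-oxiran-2-yl]methoxy}benzene
Product: 14 (2S,3S)-7-(benzyloxy)-6-{(2S)-7-(benzyloxy)-2-[4-(benzyloxy)phenyl]-2H-chromen-4-yl}-2-[3,4-bis(benzyloxy)phenyl]-3,4-dihydro-2H-chromen-3-ol
Conditions: AuCl3 (5 mol %), AgOTf (15 mol %), ClCH2CH2Cl (0.01 M), 0 °C → rt, dark
Reagents that add atoms: none
Why: Proposed new method: cationic gold(III) activates both electrophiles of 13 for intramolecular Friedel–Crafts attack by the resorcinol-diether carbons para to OBn, namely 6-endo-dig hydroarylation of the aryl propargyl ether (C4–C4a bond, 2H-chromene C ring) and 6-endo SN2-type cyclialkylation at the terminal epoxide carbon (C4′–C4a′ bond, F ring carrying the 3′-OH), so two pyran rings form in one operation while C2, C2′ and C3′ are not involved and keep the configurations set in steps 2, 4 and 6; the closest known reaction types are the AuCl3/AgOTf cyclialkylation of aryl glycidyl ethers to 3-chromanols and the Au- or Pt-catalysed hydroarylation of aryl propargyl ethers to 2H-chromenes.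

Step 9
Reactants: 14 (2S,3S)-7-(benzyloxy)-6-{(2S)-7-(benzyloxy)-2-[4-(benzyloxy)phenyl]-2H-chromen-4-yl}-2-[3,4-bis(benzyloxy)phenyl]-3,4-dihydro-2H-chromen-3-ol
Product: 16 (2R,3S,4S)-7-(benzyloxy)-2-[4-(benzyloxy)phenyl]-4-{(2S,3S)-7-(benzyloxy)-2-[3,4-bis(benzyloxy)phenyl]-3-hydroxy-3,4-dihydro-2H-chromen-6-yl}-3,4-dihydro-2H-chromen-3-ol, via C3-alkylborane 15 (not isolated)
Conditions: BH3·SMe2 (4 equiv), THF, 0 °C → rt; then 3 M NaOH, 30 % H2O2, 0 °C → rt
Reagents that add atoms: hydrogen peroxide, OO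
Why: hydroboration–oxidation adds H (to the fully substituted C4) and B (to C3) syn from the face anti to the C2 aryl group, and oxidation with retention gives 3-OH trans to 2-aryl and 4-H cis to 3-OH, i.e. the 2,3-trans-3,4-trans upper unit (the lower 3′-OH is only borylated temporarily).

Step 10
Reactants: 16 (2R,3S,4S)-7-(benzyloxy)-2-[4-(benzyloxy)phenyl]-4-{(2S,3S)-7-(benzyloxy)-2-[3,4-bis(benzyloxy)phenyl]-3-hydroxy-3,4-dihydro-2H-chromen-6-yl}-3,4-dihydro-2H-chromen-3-ol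
Product: 17 (2R,3S,4R)-4-[(2S,3S)-2-(3,4-dihydroxyphenyl)-3,7-dihydroxy-3,4-dihydro-2H-chromen-6-yl]-2-(4-hydroxyphenyl)-3,4-dihydro-2H-chromene-3,7-diol (CNP0243811.1)
Conditions: H2 (1 atm), 20 % Pd(OH)2/C, THF–MeOH 1:1, rt
Reagents that add atoms: none
Why: catalytic hydrogenolysis removes the five benzyl ethers without touching the flavan C–O or C4–aryl bonds; no stereocentre changes (the C4 descriptor goes from S to R only because the CIP priorities change).

**Compound list**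
1 | 3,4-bis(benzyloxy)benzaldehyde | O=Cc1ccc(OCc2ccccc2)c(OCc2ccccc2)c1 | starting material
2 | vinylmagnesium bromide | C=C[Mg]Br | starting material
3 | rac-1-[3,4-bis(benzyloxy)phenyl]prop-2-en-1-ol | C=CC(O)c1ccc(OCc2ccccc2)c(OCc2ccccc2)c1 | intermediate
4 | (R)-[3,4-bis(benzyloxy)phenyl][(2S)-oxiran-2-yl]methanol (erythro) | O[C@H](c1ccc(OCc2ccccc2)c(OCc2ccccc2)c1)[C@@H]1CO1 | intermediate
5 | 3-(benzyloxy)phenol | Oc1cccc(OCc2ccccc2)c1 | starting material
6 | 3-(benzyloxy)-4-bromophenol | Oc1ccc(Br)c(OCc2ccccc2)c1 | intermediate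
7 | 2-(benzyloxy)-4-{(S)-[3,4-bis(benzyloxy)phenyl][(2S)-oxiran-2-yl]methoxy}-1-bromobenzene (threo) | Brc1ccc(O[C@@H](c2ccc(OCc3ccccc3)c(OCc3ccccc3)c2)[C@@H]2CO2)cc1OCc1ccccc1 | intermediate
8 | 4-(benzyloxy)benzaldehyde | O=Cc1ccc(OCc2ccccc2)cc1 | starting material
9 | ethynyltrimethylsilane | C#C[Si](C)(C)C | starting material
10 | (S)-1-[4-(benzyloxy)phenyl]-3-(trimethylsilyl)prop-2-yn-1-ol | O[C@H](C#C[Si](C)(C)C)c1ccc(OCc2ccccc2)cc1 | intermediate
11 | (R)-1-[4-(benzyloxy)phenyl]prop-2-yn-1-ol | O[C@H](C#C)c1ccc(OCc2ccccc2)cc1 | intermediate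
12 | 1-(benzyloxy)-3-{[(1S)-1-[4-(benzyloxy)phenyl]prop-2-yn-1-yl]oxy}benzene | C#C[C@H](Oc1cccc(OCc2ccccc2)c1)c1ccc(OCc2ccccc2)cc1 | intermediate
13 | 2-(benzyloxy)-1-{(3R)-3-[3-(benzyloxy)phenoxy]-3-[4-(benzyloxy)phenyl]prop-1-yn-1-yl}-4-{(S)-[3,4-bis(benzyloxy)phenyl][(2S)-oxiran-2-yl]methoxy}benzene | C(#Cc1ccc(O[C@@H](c2ccc(OCc3ccccc3)c(OCc3ccccc3)c2)[C@@H]2CO2)cc1OCc1ccccc1)[C@H](Oc1cccc(OCc2ccccc2)c1)c1ccc(OCc2ccccc2)cc1 | intermediate
14 | (2S,3S)-7-(benzyloxy)-6-{(2S)-7-(benzyloxy)-2-[4-(benzyloxy)phenyl]-2H-chromen-4-yl}-2-[3,4-bis(benzyloxy)phenyl]-3,4-dihydro-2H-chromen-3-ol | C(c1ccccc1)Oc1ccc(cc1)[C@H]1Oc2cc(OCc3ccccc3)ccc2C(=C1)c1cc2c(cc1OCc1ccccc1)O[C@@H](c1ccc(OCc3ccccc3)c(OCc3ccccc3)c1)[C@@H](O)C2 | intermediate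
15 | C3-alkylborane of 14 (3-BH2 and 4-H cis, both anti to the 2-aryl group; 3′-O-BH2) | C(c1ccccc1)Oc1ccc(cc1)[C@H]1Oc2cc(OCc3ccccc3)ccc2[C@@H](c2cc3c(cc2OCc2ccccc2)O[C@@H](c2ccc(OCc4ccccc4)c(OCc4ccccc4)c2)[C@@H](OB)C3)[C@@H]1B | intermediate
16 | (2R,3S,4S)-7-(benzyloxy)-2-[4-(benzyloxy)phenyl]-4-{(2S,3S)-7-(benzyloxy)-2-[3,4-bis(benzyloxy)phenyl]-3-hydroxy-3,4-dihydro-2H-chromen-6-yl}-3,4-dihydro-2H-chromen-3-ol | C(c1ccccc1)Oc1ccc(cc1)[C@H]1Oc2cc(OCc3ccccc3)ccc2[C@@H](c2cc3c(cc2OCc2ccccc2)O[C@@H](c2ccc(OCc4ccccc4)c(OCc4ccccc4)c2)[C@@H](O)C3)[C@@H]1O | intermediate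
17 | (2R,3S,4R)-4-[(2S,3S)-2-(3,4-dihydroxyphenyl)-3,7-dihydroxy-3,4-dihydro-2H-chromen-6-yl]-2-(4-hydroxyphenyl)-3,4-dihydro-2H-chromene-3,7-diol | Oc1ccc([C@H]2Oc3cc(O)ccc3[C@@H](c3cc4c(cc3O)O[C@@H](c3ccc(O)c(O)c3)[C@@H](O)C4)[C@@H]2O)cc1 | target

**Step count and risks**

Total steps: 10. Longest linear sequence: 7 (steps 1, 2, 4, 7, 8, 9, 10).

Most likely to fail:

Step 8 (one-pot double cyclisation). Risks are ionisation of the benzylic aryl ethers at C2 and C2′ under Au(III) (racemisation), aryl migration on epoxide opening, and attack of the ortho-OBn oxygen on the alkyne. The fallback sets out from 7 and returns at 14, building the rings one at a time and closing the upper ring by a buffered electrophilic cyclisation instead of π-acid catalysis. Cyclialkylation of 7 alone (AuCl3/AgOTf, ClCH2CH2Cl) gives (2S,3S)-7-(benzyloxy)-2-[3,4-bis(benzyloxy)phenyl]-6-bromo-3,4-dihydro-2H-chromen-3-ol F1. Copper-free Sonogashira coupling of F1 with 12 gives (2S,3S)-7-(benzyloxy)-6-{(3R)-3-[3-(benzyloxy)phenoxy]-3-[4-(benzyloxy)phenyl]prop-1-yn-1-yl}-2-[3,4-bis(benzyloxy)phenyl]-3,4-dihydro-2H-chromen-3-ol F2. Iodocyclisation (I2, NaHCO3, MeCN, rt) gives (2S,3S)-7-(benzyloxy)-6-{(2R)-7-(benzyloxy)-2-[4-(benzyloxy)phenyl]-3-iodo-2H-chromen-4-yl}-2-[3,4-bis(benzyloxy)phenyl]-3,4-dihydro-2H-chromen-3-ol F3, and Pd-catalysed hydrodeiodination (Pd(PPh3)4, HCO2Na, DMF, 60 °C) gives 14.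

Step 6 (Mitsunobu at a p-alkoxybenzylic propargylic carbinol). The risk is partial SN1 racemisation. The fallback sets out from 8 and returns at 12, replacing the SN2 step by an enantioconvergent catalytic substitution. Ethynylmagnesium bromide followed by Ac2O in the same flask gives rac-1-[4-(benzyloxy)phenyl]prop-2-yn-1-yl acetate F4. Cu(I)–chiral pybox propargylic etherification of F4 with 5 (via a copper allenylidene, i-Pr2NEt) then gives 12 directly; this also replaces step 5.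

Step 2 (Sharpless kinetic resolution of an electron-rich aryl vinyl carbinol). The risks are slow epoxidation of the terminal alkene and Ti-promoted ionisation of the carbinol. The fallback sets out from 3 and returns at 4, separating resolution from epoxidation. Lipase acylation (CAL-B, vinyl acetate) converts the (R)-alcohol into (R)-1-[3,4-bis(benzyloxy)phenyl]prop-2-en-1-yl acetate F6 and leaves (S)-1-[3,4-bis(benzyloxy)phenyl]prop-2-en-1-ol F5. Hydroxyl-directed epoxidation of F5 (VO(acac)2, t-BuOOH, CH2Cl2) is erythro-selective (about 4:1 expected) and gives 4 after removal of the threo isomer.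

**Further compounds**
F1 | step 8 | (2S,3S)-7-(benzyloxy)-2-[3,4-bis(benzyloxy)phenyl]-6-bromo-3,4-dihydro-2H-chromen-3-ol | Brc1cc2c(cc1OCc1ccccc1)O[C@@H](c1ccc(OCc3ccccc3)c(OCc3ccccc3)c1)[C@@H](O)C2
F2 | step 8 | (2S,3S)-7-(benzyloxy)-6-{(3R)-3-[3-(benzyloxy)phenoxy]-3-[4-(benzyloxy)phenyl]prop-1-yn-1-yl}-2-[3,4-bis(benzyloxy)phenyl]-3,4-dihydro-2H-chromen-3-ol | C(#Cc1cc2c(cc1OCc1ccccc1)O[C@@H](c1ccc(OCc3ccccc3)c(OCc3ccccc3)c1)[C@@H](O)C2)[C@H](Oc1cccc(OCc2ccccc2)c1)c1ccc(OCc2ccccc2)cc1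
F3 | step 8 | (2S,3S)-7-(benzyloxy)-6-{(2R)-7-(benzyloxy)-2-[4-(benzyloxy)phenyl]-3-iodo-2H-chromen-4-yl}-2-[3,4-bis(benzyloxy)phenyl]-3,4-dihydro-2H-chromen-3-ol | C(c1ccccc1)Oc1ccc(cc1)[C@H]1Oc2cc(OCc3ccccc3)ccc2C(=C1I)c1cc2c(cc1OCc1ccccc1)O[C@@H](c1ccc(OCc3ccccc3)c(OCc3ccccc3)c1)[C@@H](O)C2
F4 | step 6 | rac-1-[4-(benzyloxy)phenyl]prop-2-yn-1-yl acetate | CC(=O)OC(C#C)c1ccc(OCc2ccccc2)cc1
F5 | step 2 | (S)-1-[3,4-bis(benzyloxy)phenyl]prop-2-en-1-ol | C=C[C@H](O)c1ccc(OCc2ccccc2)c(OCc2ccccc2)c1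
F6 | step 2 | (R)-1-[3,4-bis(benzyloxy)phenyl]prop-2-en-1-yl acetate | C=C[C@@H](OC(C)=O)c1ccc(OCc2ccccc2)c(OCc2ccccc2)c1
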